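In bicyclo[3.3.1]nonane numbering, everything rests on disconnecting the C1–C8 bond of the cyclohexanone ring (C1, C8, C7, C6, C5, C9), the bond that joins the acyl-bearing bridgehead to the gem-dimethyl carbon. The precursor is a dearomatised acylphloroglucinol: ring A is complete, C5 is quaternary and carries an allyl group and a (2R)-2-isopropenylpent-4-enyl chain. Irradiation makes the chelated C9 enol O–H, hydrogen-bonded to the C1 acyl carbonyl, a strong acid; it protonates the isopropenyl group, and the C8 cation is captured at C1. One operation closes the ring, joins two quaternary carbons and fixes C1 from C5 and C7, with a regiochemistry that ground-state acid does not give.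

Key step: step 10

Remark: (2R)-2-methylbutanoic acid 7 is taken as commercially available in enantiopure form.
Remark: the dearomatised triones 13–15 and their F analogues are drawn and named as one enol tautomer of a rapidly equilibrating set; their descriptors refer to that tautomer.
Remark: C5 is not set selectively in this route: step 8 should give both epimers at the new quaternary carbon, and the wanted one is obtained by separation.

Step 1
Reactants: 1 (4S)-4-benzyl-1,3-oxazolidin-2-one; 2 3-methylbut-2-enoyl chloride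
Product: 3 (4S)-4-benzyl-3-(3-methylbut-2-enoyl)-1,3-oxazolidin-2-one
Conditions: n-BuLi, THF, −78 °C; then 2, −78 to 0 °C
Reagents that add atoms: none
Why: N-acylation of the lithiated oxazolidinone by an acid chloride installs the auxiliary that will control C7; no stereocentre is formed.

Step 2
Reactants: 3 (4S)-4-benzyl-3-(3-methylbut-2-enoyl)-1,3-oxazolidin-2-one
Product: 4 (4S)-4-benzyl-3-[(2S)-2-(prop-1-en-2-yl)pent-4-enoyl]-1,3-oxazolidin-2-one
Conditions: NaN(SiMe3)2, THF, −78 °C; allyl iodide, −78 to −45 °C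
Reagents that add atoms: allyl iodide, C=CCI
Why: Evans alkylation in its deconjugative form: γ-deprotonation gives the chelated (Z)-dienolate, which is alkylated at the α-carbon on the face away from the benzyl group, setting the future C7 as (S) and leaving an isopropenyl group.

Step 3
Reactants: 4 (4S)-4-benzyl-3-[(2S)-2-(prop-1-en-2-yl)pent-4-enoyl]-1,3-oxazolidin-2-one
Product: 5 (2S)-2-(prop-1-en-2-yl)pent-4-en-1-ol
Conditions: LiBH4, MeOH (1 equiv), Et2O, 0 °C
Reagents that add atoms: none
Why: reductive cleavage of the N-acyl oxazolidinone to the primary alcohol; the α-centre is not enolised under these conditions, so its configuration is kept.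

Step 4
Reactants: 5 (2S)-2-(prop-1-en-2-yl)pent-4-en-1-ol
Product: 6 (2S)-2-(prop-1-en-2-yl)pent-4-en-1-yl trifluoromethanesulfonate
Conditions: Tf2O, 2,6-lutidine, CH2Cl2, −78 °C; short silica plug, used at once
Reagents that add atoms: trifluoromethanesulfonic anhydride, O=S(=O)(OS(=O)(=O)C(F)(F)F)C(F)(F)F
Why: O-sulfonylation of a primary alcohol gives the alkylating agent; the stereocentre is not touched.

Step 5
Reactants: 7 (2R)-2-methylbutanoic acid; 8 benzene-1,3,5-triol (phloroglucinol)
Product: 10 (2R)-2-methyl-1-(2,4,6-trihydroxyphenyl)butan-1-one, via acid chloride 9 (not isolated)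
Conditions: (COCl)2, DMF (cat.), CH2Cl2, 0 °C to rt; then 8, AlCl3, CH2Cl2/MeNO2, 0 °C to rt
Reagents that add atoms: none
Why: Friedel–Crafts C-acylation of phloroglucinol stops at the mono-ketone because the product is deactivated; the (R) α-centre is brought in from 7 and is carried unchanged to the target, which is why base and heat are avoided.

Step 6
Reactants: 10 (2R)-2-methyl-1-(2,4,6-trihydroxyphenyl)butan-1-one
Product: 11 (2R)-1-(3-bromo-2,4,6-trihydroxyphenyl)-2-methylbutan-1-one
Conditions: N-bromosuccinimide (1.0 equiv), THF, −78 to −30 °C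
Reagents that add atoms: N-bromosuccinimide, O=C1CCC(=O)N1Br
Why: electrophilic aromatic bromination of one of the two equivalent free ring positions; the bromine blocks the future C3 so that both later C-alkylations must take place at the other carbon.

Step 7
Reactants: 11 (2R)-1-(3-bromo-2,4,6-trihydroxyphenyl)-2-methylbutan-1-one
Product: 12 (2R)-1-[3-bromo-2,4,6-trihydroxy-5-(prop-2-en-1-yl)phenyl]-2-methylbutan-1-one
Conditions: allyl bromide (1.1 equiv), 10% aq. KOH, 0 °C
Reagents that add atoms: allyl bromide, C=CCBr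
Why: C-allylation of the phloroglucinol polyanion in water at the only remaining ring C–H; no stereocentre is formed.

Step 8
Reactants: 12 (2R)-1-[3-bromo-2,4,6-trihydroxy-5-(prop-2-en-1-yl)phenyl]-2-methylbutan-1-one; 6 (2S)-2-(prop-1-en-2-yl)pent-4-en-1-yl trifluoromethanesulfonate
Product: 14 (6S)-3,5-dihydroxy-2-[(2R)-2-methylbutanoyl]-6-(prop-2-en-1-yl)-6-[(2R)-2-(prop-1-en-2-yl)pent-4-en-1-yl]cyclohexa-2,4-dien-1-one, via bromodienone 13 (not isolated)
Conditions: LiN(SiMe3)2 (3.2 equiv), THF, −78 °C; 6, −78 to −20 °C; then aq. Na2SO3 and aq. NaH2PO4, 0 °C; preparative HPLC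
Reagents that add atoms: none
Why: alkylative dearomatisation, in which the lithium trianion is C-alkylated by the primary triflate at the allyl-bearing carbon (the acyl- and bromine-bearing carbons are deactivated) and the positive bromine of the resulting 2-bromo-1,3-dione is removed by sulfite in the work-up; the new quaternary centre C6 (later C5) gets no useful bias from the remote centre, so both epimers should form, and the (6S) epimer is separated and carried on.

Step 9
Reactants: 14 (6S)-3,5-dihydroxy-2-[(2R)-2-methylbutanoyl]-6-(prop-2-en-1-yl)-6-[(2R)-2-(prop-1-en-2-yl)pent-4-en-1-yl]cyclohexa-2,4-dien-1-one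
Product: 15 (6S)-3,5-dihydroxy-2-[(2R)-2-methylbutanoyl]-4-(3-oxobutyl)-6-(prop-2-en-1-yl)-6-[(2R)-2-(prop-1-en-2-yl)pent-4-en-1-yl]cyclohexa-2,4-dien-1-one
Conditions: methyl vinyl ketone (1.05 equiv), Et3N (0.2 equiv), CH2Cl2, 0 °C to rt
Reagents that add atoms: methyl vinyl ketone, CC(=O)C=C
Why: Michael addition of the only free enolic ring carbon (freed by the debromination) to an enone places the side chain at the future C3; no stereocentre is formed.

Step 10
Reactants: 15 (6S)-3,5-dihydroxy-2-[(2R)-2-methylbutanoyl]-4-(3-oxobutyl)-6-(prop-2-en-1-yl)-6-[(2R)-2-(prop-1-en-2-yl)pent-4-en-1-yl]cyclohexa-2,4-dien-1-one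
Product: 16 (1S,5S,7R)-4-hydroxy-8,8-dimethyl-1-[(2R)-2-methylbutanoyl]-3-(3-oxobutyl)-5,7-di(prop-2-en-1-yl)bicyclo[3.3.1]non-3-ene-2,9-dione
Conditions: hν (365 nm LED), degassed benzene (5 mM), 20 °C
Reagents that add atoms: none
Why: Excitation of the chelated enol–acyl chromophore (C9–O–H···O=C on C1) makes the enol O–H strongly acidic in the excited state, so the proton is handed to the CH2 end of the isopropenyl group held beside it on C5, and the C8 tertiary cation, paired with the triketonate, collapses onto C1. The closest known reaction type is the excited-state intramolecular proton transfer photocyclisation of dearomatised acylphloroglucinols to type A bicyclo[3.3.1]nonanetriones, whereas ground-state acid such as formic acid closes the same cations at the non-acylated carbon C3. The ring C1–C9–C5–C6–C7–C8 closes in a 6-(enolendo) cation–enolate mode through a chair with the C7 allyl group equatorial. C1 is the only new stereocentre: the three-atom tether from C5 can reach C1 only on the face of ring A that carries C6, so C5 dictates C1, and the equatorial chair is open to the (6S) epimer used, which places the C7 allyl group exo. The step needs closure at C1 in preference to C3 and to the enol oxygens; C3 is fully substituted and lies away from the chelate that delivers the proton, and the charge of the contact ion pair sits on the acyl-bearing carbon next to the departing proton. Light of 365 nm avoids the n–π* band of the side-chain ketone, and a non-polar, acid-free solvent keeps the chelate intact and suppresses the thermal pathway.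

Step 11
Reactants: 16 (1S,5S,7R)-4-hydroxy-8,8-dimethyl-1-[(2R)-2-methylbutanoyl]-3-(3-oxobutyl)-5,7-di(prop-2-en-1-yl)bicyclo[3.3.1]non-3-ene-2,9-dione
Product: 17 (1S,5S,7R)-4-hydroxy-8,8-dimethyl-1-[(2R)-2-methylbutanoyl]-5,7-bis(3-methylbut-2-en-1-yl)-3-(3-oxobutyl)bicyclo[3.3.1]non-3-ene-2,9-dione
Conditions: second-generation Hoveyda–Grubbs catalyst (10 mol%), 2-methylbut-2-ene/CH2Cl2 (1:1), 40 °C, sealed tube
Reagents that add atoms: 2-methylbut-2-ene, CC=C(C)C
Why: olefin cross-metathesis of both terminal allyl groups with a trisubstituted alkene gives the two prenyl groups; no stereocentre is touched.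

Step 12
Reactants: 17 (1S,5S,7R)-4-hydroxy-8,8-dimethyl-1-[(2R)-2-methylbutanoyl]-5,7-bis(3-methylbut-2-en-1-yl)-3-(3-oxobutyl)bicyclo[3.3.1]non-3-ene-2,9-dione
Product: 18 (1S,5S,7R)-4-hydroxy-3-(3-hydroxy-3-methylbutyl)-8,8-dimethyl-1-[(2R)-2-methylbutanoyl]-5,7-bis(3-methylbut-2-en-1-yl)bicyclo[3.3.1]non-3-ene-2,9-dione
Conditions: MeMgBr (4 equiv), THF, −78 to −40 °C; aq. NH4Cl
Reagents that add atoms: methylmagnesium bromide, C[Mg]Br
Why: Grignard addition to the unhindered methyl ketone; the first equivalent turns the vinylogous acid into its enolate, which protects C2 and C4, while the C9 ketone and the bridgehead acyl ketone are shielded by quaternary carbons, and no new stereocentre is formed.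

Compound list
1 | (4S)-4-benzyl-1,3-oxazolidin-2-one | O=C1N[C@@H](Cc2ccccc2)CO1 | starting material
2 | 3-methylbut-2-enoyl chloride | CC(C)=CC(Cl)=O | starting material
3 | (4S)-4-benzyl-3-(3-methylbut-2-enoyl)-1,3-oxazolidin-2-one | CC(C)=CC(=O)N1[C@@H](Cc2ccccc2)COC1=O | intermediate
4 | (4S)-4-benzyl-3-[(2S)-2-(prop-1-en-2-yl)pent-4-enoyl]-1,3-oxazolidin-2-one | O=C([C@@H](CC=C)C(C)=C)N1[C@@H](Cc2ccccc2)COC1=O | intermediate
5 | (2S)-2-(prop-1-en-2-yl)pent-4-en-1-ol | OC[C@@H](CC=C)C(C)=C | intermediate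
6 | (2S)-2-(prop-1-en-2-yl)pent-4-en-1-yl trifluoromethanesulfonate | O=S(=O)(OC[C@@H](CC=C)C(C)=C)C(F)(F)F | intermediate
7 | (2R)-2-methylbutanoic acid | CC[C@@H](C)C(=O)O | starting material
8 | benzene-1,3,5-triol (phloroglucinol) | Oc1cc(O)cc(O)c1 | starting material
9 | (2R)-2-methylbutanoyl chloride | CC[C@@H](C)C(Cl)=O | intermediate
10 | (2R)-2-methyl-1-(2,4,6-trihydroxyphenyl)butan-1-one | CC[C@@H](C)C(=O)c1c(O)cc(O)cc1O | intermediate
11 | (2R)-1-(3-bromo-2,4,6-trihydroxyphenyl)-2-methylbutan-1-one | CC[C@@H](C)C(=O)c1c(O)cc(O)c(Br)c1O | intermediate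
12 | (2R)-1-[3-bromo-2,4,6-trihydroxy-5-(prop-2-en-1-yl)phenyl]-2-methylbutan-1-one | CC[C@@H](C)C(=O)c1c(O)c(CC=C)c(O)c(Br)c1O | intermediate
13 | (6S)-4-bromo-3,5-dihydroxy-2-[(2R)-2-methylbutanoyl]-6-(prop-2-en-1-yl)-6-[(2R)-2-(prop-1-en-2-yl)pent-4-en-1-yl]cyclohexa-2,4-dien-1-one | CC[C@@H](C)C(=O)C1=C(O)C(Br)=C(O)[C@](CC=C)(C[C@@H](CC=C)C(C)=C)C1=O | intermediate
14 | (6S)-3,5-dihydroxy-2-[(2R)-2-methylbutanoyl]-6-(prop-2-en-1-yl)-6-[(2R)-2-(prop-1-en-2-yl)pent-4-en-1-yl]cyclohexa-2,4-dien-1-one | CC[C@@H](C)C(=O)C1=C(O)C=C(O)[C@](CC=C)(C[C@@H](CC=C)C(C)=C)C1=O | intermediate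
15 | (6S)-3,5-dihydroxy-2-[(2R)-2-methylbutanoyl]-4-(3-oxobutyl)-6-(prop-2-en-1-yl)-6-[(2R)-2-(prop-1-en-2-yl)pent-4-en-1-yl]cyclohexa-2,4-dien-1-one | CC[C@@H](C)C(=O)C1=C(O)C(CCC(C)=O)=C(O)[C@](CC=C)(C[C@@H](CC=C)C(C)=C)C1=O | intermediate
16 | (1S,5S,7R)-4-hydroxy-8,8-dimethyl-1-[(2R)-2-methylbutanoyl]-3-(3-oxobutyl)-5,7-di(prop-2-en-1-yl)bicyclo[3.3.1]non-3-ene-2,9-dione | CC[C@@H](C)C(=O)[C@]12C(=O)C(CCC(C)=O)=C(O)[C@](CC=C)(C[C@@H](CC=C)C1(C)C)C2=O | intermediate
17 | (1S,5S,7R)-4-hydroxy-8,8-dimethyl-1-[(2R)-2-methylbutanoyl]-5,7-bis(3-methylbut-2-en-1-yl)-3-(3-oxobutyl)bicyclo[3.3.1]non-3-ene-2,9-dione | CC[C@@H](C)C(=O)[C@]12C(=O)C(CCC(C)=O)=C(O)[C@](CC=C(C)C)(C[C@@H](CC=C(C)C)C1(C)C)C2=O | intermediate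
18 | (1S,5S,7R)-4-hydroxy-3-(3-hydroxy-3-methylbutyl)-8,8-dimethyl-1-[(2R)-2-methylbutanoyl]-5,7-bis(3-methylbut-2-en-1-yl)bicyclo[3.3.1]non-3-ene-2,9-dione | CC[C@@H](C)C(=O)[C@]12C(=O)C(CCC(C)(C)O)=C(O)[C@](CC=C(C)C)(C[C@@H](CC=C(C)C)C1(C)C)C2=O | target

Total step count: 12. Longest linear sequence: 9 steps (steps 1–4 and 8–12).

Steps most likely to fail

Step 10 (key step). The excited chelate may relax without passing its proton to the alkene, the ion pair may close on an enol oxygen or at C3, or the dienone may add to an allyl group in a [2+2] mode. The fallback closes the same ring thermally on an acyl-free, symmetric precursor and adds the acyl group afterwards; it sets out from 6 and comes back to the route at 16. 1,3,5-Trimethoxybenzene is lithiated (n-BuLi, TMEDA, THF, 0 °C) and alkylated with 6 to give the alkylated trimethoxybenzene F1. NaSEt in DMF at 110 °C should remove the unhindered methyl group para to the side chain and give the phenol F2. Para-selective dearomative C-allylation (allyl methyl carbonate, Pd(PPh3)4, THF) gives the symmetric dienone F3, whose quaternary carbon is not yet a stereocentre. Formic acid at room temperature protonates the isopropenyl group; one of the two enol-ether carbons closes the ring through the chair with the allyl group equatorial and the oxocarbenium ion loses its methyl group, giving the bicyclic enol ether F4, so that C7 alone fixes C1 and C5. C3 is then blocked as the silane F5 (lithium 2,2,6,6-tetramethylpiperidide, Me3SiCl, THF, −78 °C). Bridgehead lithiation with the same base and quenching with acid chloride 9 gives the bridgehead ketone F6. Bu4NF removes the silyl group to give the enol ether F7, LiCl in DMSO at 120 °C cleaves the methyl ether to the vinylogous acid F8, and Michael addition to methyl vinyl ketone (Et3N, CH2Cl2) gives 16.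

Step 8. The new quaternary carbon may form with poor facial selectivity, and O-alkylation by the hindered triflate may compete. The fallback sets this carbon by chirality transfer in a sigmatropic shift; it sets out from 11 and comes back at 17. Compound 11 is C-alkylated with 6 at its only free ring position (LiN(SiMe3)2, THF, −78 to −20 °C) to give the arene F9. Mitsunobu etherification of the non-chelated hydroxyl para to the acyl group with (S)-but-3-en-2-ol (PPh3, diisopropyl azodicarboxylate, THF) gives, with inversion, the (R)-configured allylic aryl ether F10. Aromatic Claisen rearrangement (toluene, 100 °C) through the chair with the methyl group equatorial should deliver an (E)-but-2-enyl group to the alkylated ortho carbon on one face only, the brominated ortho carbon being the poorer terminus; this gives the bromodienone F11, which is debrominated in the work-up (aq. Na2SO3) to the dienone F12. Michael addition to methyl vinyl ketone as in step 9 gives the ketone F13, irradiation as in step 10 gives the bicycle F14, and cross-metathesis with 2-methylbut-2-ene as in step 11 turns both the butenyl and the allyl group into prenyl groups, which is 17.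

Step 12. The Grignard reagent may attack the bridging ketone or the bridgehead acyl group, or may only enolise the methyl ketone. The fallback moves the addition to the dearomatised stage; it sets out from 15 and comes back at 18. Compound 15 is treated with MeMgBr (5 equiv, THF, −78 to 0 °C): its two enol protons are removed first, so every ring and acyl carbonyl is masked in the dianion and only the side-chain ketone can be attacked, giving the tertiary alcohol F15. Irradiation as in step 10 gives the bicyclic alcohol F16, and cross-metathesis as in step 11 gives 18.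

Further compounds
F1 | step 10 | 1,3,5-trimethoxy-2-[(2R)-2-(prop-1-en-2-yl)pent-4-en-1-yl]benzene | COc1cc(OC)c(C[C@@H](CC=C)C(C)=C)c(OC)c1
F2 | step 10 | 3,5-dimethoxy-4-[(2R)-2-(prop-1-en-2-yl)pent-4-en-1-yl]phenol | COc1cc(O)cc(OC)c1C[C@@H](CC=C)C(C)=C
F3 | step 10 | 3,5-dimethoxy-4-(prop-2-en-1-yl)-4-[(2R)-2-(prop-1-en-2-yl)pent-4-en-1-yl]cyclohexa-2,5-dien-1-one | COC1=CC(=O)C=C(OC)C1(CC=C)C[C@@H](CC=C)C(C)=C
F4 | step 10 | (1R,5S,7R)-4-methoxy-8,8-dimethyl-5,7-di(prop-2-en-1-yl)bicyclo[3.3.1]non-3-ene-2,9-dione | [C@H]12C(=O)C=C(OC)[C@](CC=C)(C[C@@H](CC=C)C1(C)C)C2=O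
F5 | step 10 | 3-trimethylsilyl derivative of F4 | [C@H]12C(=O)C([Si](C)(C)C)=C(OC)[C@](CC=C)(C[C@@H](CC=C)C1(C)C)C2=O
F6 | step 10 | 1-[(2R)-2-methylbutanoyl]-3-trimethylsilyl derivative of F4 | CC[C@@H](C)C(=O)[C@]12C(=O)C([Si](C)(C)C)=C(OC)[C@](CC=C)(C[C@@H](CC=C)C1(C)C)C2=O
F7 | step 10 | (1S,5S,7R)-4-methoxy-8,8-dimethyl-1-[(2R)-2-methylbutanoyl]-5,7-di(prop-2-en-1-yl)bicyclo[3.3.1]non-3-ene-2,9-dione | CC[C@@H](C)C(=O)[C@]12C(=O)C=C(OC)[C@](CC=C)(C[C@@H](CC=C)C1(C)C)C2=O
F8 | step 10 | (1S,5S,7R)-4-hydroxy-8,8-dimethyl-1-[(2R)-2-methylbutanoyl]-5,7-di(prop-2-en-1-yl)bicyclo[3.3.1]non-3-ene-2,9-dione | CC[C@@H](C)C(=O)[C@]12C(=O)C=C(O)[C@](CC=C)(C[C@@H](CC=C)C1(C)C)C2=O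
F9 | step 8 | (2R)-1-{3-bromo-2,4,6-trihydroxy-5-[(2R)-2-(prop-1-en-2-yl)pent-4-en-1-yl]phenyl}-2-methylbutan-1-one | CC[C@@H](C)C(=O)c1c(O)c(Br)c(O)c(C[C@@H](CC=C)C(C)=C)c1O
F10 | step 8 | (2R)-1-{3-bromo-4-[(2R)-but-3-en-2-yloxy]-2,6-dihydroxy-5-[(2R)-2-(prop-1-en-2-yl)pent-4-en-1-yl]phenyl}-2-methylbutan-1-one | CC[C@@H](C)C(=O)c1c(O)c(Br)c(O[C@H](C)C=C)c(C[C@@H](CC=C)C(C)=C)c1O
F11 | step 8 | (6S)-4-bromo-6-[(2E)-but-2-en-1-yl]-3,5-dihydroxy-2-[(2R)-2-methylbutanoyl]-6-[(2R)-2-(prop-1-en-2-yl)pent-4-en-1-yl]cyclohexa-2,4-dien-1-one | CC[C@@H](C)C(=O)C1=C(O)C(Br)=C(O)[C@](C/C=C/C)(C[C@@H](CC=C)C(C)=C)C1=O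
F12 | step 8 | (6S)-6-[(2E)-but-2-en-1-yl]-3,5-dihydroxy-2-[(2R)-2-methylbutanoyl]-6-[(2R)-2-(prop-1-en-2-yl)pent-4-en-1-yl]cyclohexa-2,4-dien-1-one | CC[C@@H](C)C(=O)C1=C(O)C=C(O)[C@](C/C=C/C)(C[C@@H](CC=C)C(C)=C)C1=O
F13 | step 8 | 4-(3-oxobutyl) derivative of F12 | CC[C@@H](C)C(=O)C1=C(O)C(CCC(C)=O)=C(O)[C@](C/C=C/C)(C[C@@H](CC=C)C(C)=C)C1=O
F14 | step 8 | (1S,5S,7R)-5-[(2E)-but-2-en-1-yl]-4-hydroxy-8,8-dimethyl-1-[(2R)-2-methylbutanoyl]-3-(3-oxobutyl)-7-(prop-2-en-1-yl)bicyclo[3.3.1]non-3-ene-2,9-dione | CC[C@@H](C)C(=O)[C@]12C(=O)C(CCC(C)=O)=C(O)[C@](C/C=C/C)(C[C@@H](CC=C)C1(C)C)C2=O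
F15 | step 12 | (6S)-3,5-dihydroxy-4-(3-hydroxy-3-methylbutyl)-2-[(2R)-2-methylbutanoyl]-6-(prop-2-en-1-yl)-6-[(2R)-2-(prop-1-en-2-yl)pent-4-en-1-yl]cyclohexa-2,4-dien-1-one | CC[C@@H](C)C(=O)C1=C(O)C(CCC(C)(C)O)=C(O)[C@](CC=C)(C[C@@H](CC=C)C(C)=C)C1=O
F16 | step 12 | (1S,5S,7R)-4-hydroxy-3-(3-hydroxy-3-methylbutyl)-8,8-dimethyl-1-[(2R)-2-methylbutanoyl]-5,7-di(prop-2-en-1-yl)bicyclo[3.3.1]non-3-ene-2,9-dione | CC[C@@H](C)C(=O)[C@]12C(=O)C(CCC(C)(C)O)=C(O)[C@](CC=C)(C[C@@H](CC=C)C1(C)C)C2=O
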